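## The problem

Compound 12 is a lignan lactone in which one γ-butyrolactone carries both aryl units. Ring A (4-hydroxy-3-methoxyphenyl) is attached to Cβ (C4) through a benzylic CH2. Ring B (3-hydroxy-4,5-dimethoxyphenyl) is attached to Cα (C3) through an exocyclic E-configured C=CH bond. The skeleton itself is easy to reach, so the task is to join three simple pieces in few operations while fixing one stereocentre and one alkene geometry.

Cβ (R) is the only stereocentre. No neighbouring centre can set it, so it must come from a chiral building block, reagent or catalyst. It can influence only the alkene geometry, through allylic strain against ring B. Cβ is also allylic and is the γ-position of the arylidene lactone, so strong base or hot acid can remove its proton. That would racemise it or move the double bond into the ring, giving a butenolide in which the stereocentre is lost.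

The trisubstituted alkene rules out hydrogenolysis and any late reduction. The two phenols are acidic and easily oxidised and must be masked during organometallic steps, and the lactone carbonyl is open to hard nucleophiles.

The enabling feature is the 1,3-relationship of the benzylic CH2 and Cα across Cβ. Joining these two carbons gives a cyclopropane (CH2, Cβ, Cα) fused to the lactone. If Cα also bears a phosphonate, that ring is electrophilic at CH2 toward a ring A nucleophile. Once opened, it is nucleophilic at Cα as an olefination reagent for a ring B aldehyde.

## Retrosynthesis

**12 ⇒ 11.** Only the two phenolic O–H groups are touched; they are traced back to the O–CH2 bonds of two methoxymethyl acetals in 11. Benzyl ethers are excluded because hydrogenolysis would also saturate Cα=CH, and acyl groups because they would not survive an aryl Grignard reagent. The acetal is inert to magnesium, copper and enolates, and both copies leave in one mildly acidic operation. Compound 11 is no simpler in skeleton, but it has no acidic protons, which every earlier step requires. The forward reaction must cleave two aryl acetals without shifting or inverting the alkene, and without letting the released one-carbon electrophile alkylate the electron-rich rings.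

**11 ⇒ 4 + 7 + 9 (through 10).** Two skeletal bonds are cut together: the ring A aryl–CH2 bond and Cα=CH.
- Cutting Cα=CH alone leaves a β-benzyl lactone that still holds the stereocentre and needs a separate activation of Cα.
- Cutting CH2–Cβ (benzyl nucleophile plus butenolide) would create the stereocentre during C–C bond formation and would need an asymmetric catalyst or auxiliary.
- Cutting aryl–CH2 leaves Cβ a spectator. The electrophile is the cyclopropane CH2 of 4 and the leaving group is Cα itself. The phosphonate makes the departing carbanion 10 stable enough to leave and ready to olefinate 9.

This is the largest simplification available: the C25 compound 11 falls into a small bicyclic core and two simple arenes. The forward reaction must attack C6 of 4 rather than C5, the carbonyl or phosphorus. It must leave no aryl-metal behind when 9 enters, and it must deliver the E alkene.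

**4 ⇒ 1 + 2 (through 3).** The cyclopropane bonds Cα–CH2 and Cα–Cβ and the acyl C–O bond of the lactone are cut. This returns Cα with both acceptors as 1, and the CH2–CH–CH2O unit as 2. Carbene cyclopropanation of an allyl ester would form the same bicycle, but it would need an enantioselective catalyst for an acceptor/acceptor carbene. The bis-electrophile route takes the configuration from a commodity chiral building block in one operation. The forward reaction must open the epoxide of 2 at its CH2 first and re-close to epoxide 3. It must then form the three-membered ring with inversion at the stereocentre and place the ester, not the phosphonate, cis to the alkoxymethyl arm so that lactonisation can follow.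

**7 ⇒ 6 ⇒ 5, and 9 ⇒ 8.** The C–Mg bond of 7 goes back to the C–Br bond of 6, and the acetal O–CH2 bonds of 6 and 9 go back to the phenols 5 and 8. Both 5 and 8 are catalogue compounds that already carry the full oxygenation pattern, so no regioselective arene chemistry is needed. The forward reactions are routine, but the titre of 7 must be known accurately because the key step depends on stoichiometry.

## Roads not taken

**Alternative 1:** Ring B is built rather than bought. Its C1'–C6' and C2'–C3' bonds are cut, which leads to the Cα-propioloyl lactone A2 and 3,4-dimethoxyfuran A3. In the forward direction, the terminal ynone of A2 adds across the 2,5-positions of A3 in a Diels–Alder reaction. Acid-induced aromatisation then gives the aroyl lactone A1 with the 3-phenol free.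

- *Merits.* The symmetrical diene removes any regiochemical question in the cycloaddition. The oxygen bridge should open away from the acyl-bearing carbon, which is the direction needed. The hydroxyl of ring B emerges differentiated from the two methoxy groups without a protecting group. On this point the road beats the chosen plan, which has to add and remove one acetal on ring B.
- *Weak points.* A1 is at the wrong oxidation level: Cα carries C=O where 12 needs =CH. Reduction and E-selective dehydration would have to follow, on a β-keto lactone prone to retro-Claisen cleavage and in the presence of a free phenol. A2 combines a doubly activated Cα–H with an unhindered ynone, so it is likely to consume itself by Michael addition or by O-cyclisation of its enol. A3 is costly and acid-labile.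
- *Comparison.* The step does nothing for the central problem, because A2 must already contain Cβ and the ring A benzyl group. Aldehyde 8 supplies the finished ring B from the catalogue. The chosen plan therefore reaches 11 in one step from the stage at which this road would only begin to assemble A2.

**Alternative 2:** The Cα–Cβ bond is cut, which unfolds the lactone into the isomeric coniferyl-type cinnamate ester A5. In the forward direction, one-electron oxidation of the styrene of A5 would trigger attack by the cinnamate α-carbon on the carbon next to CH2O (5-exo closure). Loss of the α-proton and hydrogen-atom transfer to the benzylic radical would then give the bis-silyl ether A4.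

- *Merits.* This would be the shortest and most atom-economical route. It is a redox-neutral isomerisation with no organometallic reagent and no phosphorus waste. In step and atom economy it is better than the chosen plan.
- *Weak points.* These are mechanistic.
  - Both arenes of A5 are electron-rich, and the trioxygenated ring B competes as the site of oxidation.
  - The cinnamate α-carbon is the electron-poor terminus of its alkene and a poor partner for a radical cation.
  - The ester must adopt its disfavoured conformer for 5-exo closure.
  - [2+2] cycloaddition and Friedel–Crafts-type closure to aryltetralin skeletons are the more natural outlets.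
  - The radical cation offers no binding site for a chiral controller, so Cβ would form as a racemate and the alkene geometry would be decided by an uncontrolled deprotonation.
- *Comparison.* The chosen plan answers with polar, predictable bond formation, a stereocentre bought with 2, and an olefination with an inherent E preference.

**Alternative 3:** The Cγ–O bond is cut, leading to the prochiral oxetanyl acrylic acid A7. A chiral phosphoric acid would activate the oxetane, and the carboxyl oxygen would open one of the two enantiotopic CH2–O bonds. This closes the lactone and gives the hydroxymethyl lactone A6.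

- *Merits.* The stereocentre comes from a catalyst acting on an achiral substrate. Either enantiomer is accessible. The E alkene is secured before the lactone forms, and acid-catalysed oxetane desymmetrisation by internal nucleophiles is an established reaction class. As a piece of stereocontrol it is more general than a chiral-pool purchase.
- *Weak points.* The key step leaves ring A unattached. The hydroxyl of A6 would have to become a leaving group and be displaced by a ring A organometallic. That carbon adjoins the vinylogously acidic, allylic Cβ–H, so elimination with loss of the stereocentre, or conjugate attack on the arylidene lactone, are likely competitors. A7 itself needs several steps from an oxetane building block and 9, its conjugated acid is a weak nucleophile, and the enantiomeric purity would depend on catalyst fit.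
- *Comparison.* The chosen plan forms the same aryl–CH2 bond on a substrate that has no acidic Cβ–H problem and no enoate. It forms that bond together with the alkene, in roughly half the number of operations.

Key step: step 5

Assumption: the anion of 1 is taken to attack 2 first at the epoxide CH2, as malonate-type anions do. Initial displacement of chloride would lead to the enantiomer of 4, so the enantiomeric purity of 4 is to be checked before step 5.

## Route

**Step 1**
Reactants: 1 triethyl phosphonoacetate; 2 (R)-epichlorohydrin
Product: 4 diethyl [(1R,5S)-2-oxo-3-oxabicyclo[3.1.0]hexan-1-yl]phosphonate, via epoxy phosphonoacetate 3 (not isolated)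
Conditions: NaOEt (1.1 equiv), EtOH, 0 °C → rt, then 70 °C
Reagents that add atoms: none
Why: This is the double alkylation of an active methylene compound with epichlorohydrin followed by lactonisation, known for malonates and sulfonylacetonitriles: the sodium salt of 1 opens the epoxide of 2 at its CH2, the chlorohydrin alkoxide closes to epoxide 3, and the re-formed carbanion opens 3 at the stereocentre by 3-exo-tet attack with inversion. C5 of 4 is therefore set by 2, and C1 follows from it because the bulkier phosphonate should settle trans to the alkoxymethyl arm and only the isomer with the ester cis to that arm can close the necessarily cis-fused lactone.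

**Step 2**
Reactants: 5 4-bromo-2-methoxyphenol
Product: 6 4-bromo-2-methoxy-1-(methoxymethoxy)benzene
Conditions: MOMCl, iPr2NEt, CH2Cl2, 0 °C → rt
Reagents that add atoms: chloromethyl methyl ether (MOMCl), COCCl
Why: Williamson-type O-alkylation of a phenol with a reactive α-chloro ether. The resulting acetal has no acidic proton and is inert to magnesium, cuprates and enolates.

**Step 3**
Reactants: 6 4-bromo-2-methoxy-1-(methoxymethoxy)benzene
Product: 7 3-methoxy-4-(methoxymethoxy)phenylmagnesium bromide (THF solution, titrated and used directly)
Conditions: Mg turnings (I2-activated), LiCl, THF, 25–40 °C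
Reagents that add atoms: magnesium, [Mg]
Why: Grignard formation by direct magnesium insertion into an aryl bromide, with LiCl to speed insertion and keep the reagent soluble. The magnesium sits meta and para to the ether groups, so no chelation or elimination pathway is open.

**Step 4**
Reactants: 8 3-hydroxy-4,5-dimethoxybenzaldehyde
Product: 9 3,4-dimethoxy-5-(methoxymethoxy)benzaldehyde
Conditions: MOMCl, iPr2NEt, CH2Cl2, 0 °C → rt
Reagents that add atoms: chloromethyl methyl ether (MOMCl), COCCl
Why: The same Williamson-type O-alkylation as in step 2. The amine base leaves the aldehyde untouched, and removing the phenolic proton prevents quenching of enolate 10 in step 5.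

**Step 5**
Reactants: 4 diethyl [(1R,5S)-2-oxo-3-oxabicyclo[3.1.0]hexan-1-yl]phosphonate; 7 3-methoxy-4-(methoxymethoxy)phenylmagnesium bromide; 9 3,4-dimethoxy-5-(methoxymethoxy)benzaldehyde
Product: 11 (3E,4R)-3-[3,4-dimethoxy-5-(methoxymethoxy)benzylidene]-4-[3-methoxy-4-(methoxymethoxy)benzyl]dihydrofuran-2(3H)-one, via bromomagnesium phosphonoenolate 10 (not isolated)
Conditions: 4 (1.3 equiv), CuI (20 mol %), THF, −30 °C, slow addition of 7 (1.2 equiv), then 0 °C; 9 (1.0 equiv), 0 → 50 °C; aq NH4Cl
Reagents that add atoms: none
Why: Proposed new method: CuI converts part of 7 into the cuprate Ar2CuMgBr (monovalent copper, Ar = ring A aryl), which attacks the σ* orbital of the C1–C6 bond of 4 from the rear of C6 (SN2-type homoconjugate addition through a trivalent copper σ-alkyl species, then reductive elimination), forming the aryl–CH2 bond and expelling C1 as the chelated, doubly stabilised enolate 10. Enolate 10 is the species a base would generate from an α-phosphono lactone, so it adds to the formyl group of 9 and the β-alkoxide collapses through an oxaphosphetane with loss of (EtO)2P(O)OMgBr (Horner–Wadsworth–Emmons olefination), forming Cα=CH. The closest known reaction types are the CuI-catalysed Grignard opening of ester-activated cyclopropane-fused lactones at their CH2, the ring-opening/Wittig annulations of acyl-substituted cyclopropylphosphonium salts, the Grignard conjugate addition–olefination of α-phosphono butenolides and magnesium-mediated Horner–Wadsworth–Emmons reactions; the intermolecular three-component union through a cyclopropyl phosphonate is the new element. No ring is closed (the cyclopropane opens, the lactone stays intact) and no stereocentre is created: C5 of 4 is not a reacting centre and becomes Cβ of 11 with its substituents in the same spatial order, the descriptor changing from S to R only because phosphorus leaves the neighbouring carbon. Attack at C6 rather than C5 rests on sterics (CH2 against a ring-fusion CH) and on overlap, since the C1–C6 bond rises out of the lactone plane and aligns with the carbonyl π* orbital whereas C1–C5 lies in that plane; the quaternary C1 with its bulky phosphonate shields the carbonyl, and the low temperature protects phosphorus. Chemoselectivity toward 9 is secured by stoichiometry and order of addition: 7 is added slowly and kept below 4 so that no free aryl-metal remains, unreacted 4 is inert to aldehydes, and 9 is the limiting component. E geometry is expected because addition of the stabilised magnesium enolate is reversible, so elimination runs through the less crowded adduct that places ring B anti to the lactone carbonyl, which is also the thermodynamically preferred arrangement. The only bases left at the end are excess 10 and (EtO)2P(O)OMgBr, both too weak to deprotonate Cβ of 11.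

**Step 6**
Reactants: 11 (3E,4R)-3-[3,4-dimethoxy-5-(methoxymethoxy)benzylidene]-4-[3-methoxy-4-(methoxymethoxy)benzyl]dihydrofuran-2(3H)-one
Product: 12 (3E,4R)-3-(3-hydroxy-4,5-dimethoxybenzylidene)-4-(4-hydroxy-3-methoxybenzyl)dihydrofuran-2(3H)-one
Conditions: conc. HCl (cat.), MeOH–THF, rt → 40 °C
Reagents that add atoms: none
Why: Acid-catalysed transacetalisation of aryl MOM ethers, in which methanol traps the methoxymethyl cation before it can alkylate either electron-rich ring. The conjugated alkene and Cβ are not engaged under mild acid, and any methanolysis of the γ-lactone should revert on concentration.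

## Compound list

1 | triethyl phosphonoacetate | CCOC(=O)CP(=O)(OCC)OCC | starting material
2 | (R)-epichlorohydrin, (2R)-2-(chloromethyl)oxirane | ClC[C@H]1CO1 | starting material
3 | ethyl 2-(diethoxyphosphoryl)-3-[(2R)-oxiran-2-yl]propanoate (C2 epimers) | CCOC(=O)C(C[C@@H]1CO1)P(=O)(OCC)OCC | intermediate
4 | diethyl [(1R,5S)-2-oxo-3-oxabicyclo[3.1.0]hexan-1-yl]phosphonate | C1[C@H]2COC(=O)[C@@]12P(=O)(OCC)OCC | intermediate
5 | 4-bromo-2-methoxyphenol | COc1cc(Br)ccc1O | starting material
6 | 4-bromo-2-methoxy-1-(methoxymethoxy)benzene | COCOc1ccc(Br)cc1OC | intermediate
7 | 3-methoxy-4-(methoxymethoxy)phenylmagnesium bromide | COCOc1ccc([Mg]Br)cc1OC | intermediate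
8 | 3-hydroxy-4,5-dimethoxybenzaldehyde | COc1cc(C=O)cc(O)c1OC | starting material
9 | 3,4-dimethoxy-5-(methoxymethoxy)benzaldehyde | COCOc1cc(C=O)cc(OC)c1OC | intermediate
10 | bromomagnesium enolate of diethyl {(4S)-4-[3-methoxy-4-(methoxymethoxy)benzyl]-2-oxotetrahydrofuran-3-yl}phosphonate (same spatial arrangement at C4 as in 12) | COCOc1ccc(C[C@H]2COC(O[Mg]Br)=C2P(=O)(OCC)OCC)cc1OC | intermediate
11 | (3E,4R)-3-[3,4-dimethoxy-5-(methoxymethoxy)benzylidene]-4-[3-methoxy-4-(methoxymethoxy)benzyl]dihydrofuran-2(3H)-one | COCOc1ccc(C[C@H]2COC(=O)/C2=C/c2cc(OCOC)c(OC)c(OC)c2)cc1OC | intermediate
12 | (3E,4R)-3-(3-hydroxy-4,5-dimethoxybenzylidene)-4-(4-hydroxy-3-methoxybenzyl)dihydrofuran-2(3H)-one | COc1cc(C[C@H]2COC(=O)/C2=C/c2cc(O)c(OC)c(OC)c2)ccc1O | target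

## Step count and least certain steps

Total: 6 steps. Longest linear sequence: 4 steps (5 → 6 → 7 → 11 → 12, that is steps 2, 3, 5 and 6).

**Step 5 (key step, new method).** Three processes can fail.
- The aryl cuprate is a weaker nucleophile than alkyl cuprates and may open the cyclopropane too slowly, so that direct Grignard attack at the lactone carbonyl or at phosphorus takes over.
- Aryl-metal left in the flask may add to the aldehyde.
- The magnesium β-alkoxy phosphonate may eliminate reluctantly, or with eroded E selectivity, because ring B is pushed against the Cβ substituent.

The fallback keeps the homoconjugate addition but moves it to the ester-activated cyclopropane, for which the copper-catalysed Grignard opening is established, and it replaces the olefination by an aldol condensation. It sets out from 2, 7 and 9. Diethyl malonate and 2 with NaOEt in EtOH give ethyl (1S,5R)-2-oxo-3-oxabicyclo[3.1.0]hexane-1-carboxylate F1. Reagent 7 with CuI in THF at −30 °C opens it to ethyl (4R)-4-[3-methoxy-4-(methoxymethoxy)benzyl]-2-oxotetrahydrofuran-3-carboxylate F2. Krapcho dealkoxycarbonylation (LiCl, wet DMSO, 140 °C) gives (4R)-4-[3-methoxy-4-(methoxymethoxy)benzyl]dihydrofuran-2(3H)-one F3. LiN(SiMe3)2 and then 9 at −78 °C give the trans aldol (3S,4R)-3-{[3,4-dimethoxy-5-(methoxymethoxy)phenyl](hydroxy)methyl}-4-[3-methoxy-4-(methoxymethoxy)benzyl]dihydrofuran-2(3H)-one F4. MsCl/Et3N converts this into its methanesulfonate F5, and DBU eliminates it by an E1cB process to the conjugated E alkene. The sequence comes back to the route at 11.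

**Step 1.** The cyclopropane may close with the phosphonate rather than the ester on the side of the alkoxymethyl arm. Lactonisation is then blocked and the alkoxide is diverted to phosphorus. Partial direct displacement of chloride would erode the enantiomeric purity, and C-to-O phosphoryl migration could intervene on heating.

The fallback changes the nucleophile and the way the lactone forms. It sets out from 2 and uses diethyl cyanomethylphosphonate with NaOEt in EtOH. The linear nitrile is far smaller than the phosphonate, so it should end up cis to the alkoxide, which adds to it in a Pinner-type closure. This gives the cyclic imidate diethyl [(1R,5S)-2-imino-3-oxabicyclo[3.1.0]hexan-1-yl]phosphonate F6. Dilute aqueous HCl hydrolyses the imidate, and the sequence comes back at 4.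

**Step 6.** Acid may isomerise the alkene (E to Z, or exocyclic to endocyclic). The released one-carbon electrophile may alkylate the electron-rich rings. The more hindered ring B acetal may also cleave incompletely.

The fallback replaces acid-labile protection with fluoride-labile protection. It sets out from 5 and 8, with 4 used unchanged. iPr3SiCl and imidazole in DMF give (4-bromo-2-methoxyphenoxy)triisopropylsilane F7 and 3,4-dimethoxy-5-(triisopropylsilyloxy)benzaldehyde F8. Mg and LiCl in THF convert the bromide into 3-methoxy-4-(triisopropylsilyloxy)phenylmagnesium bromide F9. The conditions of step 5 lead through the bromomagnesium enolate of diethyl {(4S)-4-[3-methoxy-4-(triisopropylsilyloxy)benzyl]-2-oxotetrahydrofuran-3-yl}phosphonate F10 to the bis(triisopropylsilyl) ether of 12 F11. Bu4NF buffered with AcOH in THF at 0 °C removes both silyl groups, and the sequence comes back at 12.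

**Step 3.** Insertion into the electron-rich bromide may start slowly and be accompanied by Wurtz-type homocoupling. The resulting uncertain titre would upset the stoichiometric balance on which step 5 depends.

The fallback replaces insertion by halogen–metal exchange. It sets out from 6. n-BuLi in THF at −78 °C gives 3-methoxy-4-(methoxymethoxy)phenyllithium F12 faster than any acetal-directed deprotonation can occur. MgBr2·OEt2 then transmetalates it, and the sequence comes back at 7.

## Further compounds

F1 | step 5 | ethyl (1S,5R)-2-oxo-3-oxabicyclo[3.1.0]hexane-1-carboxylate | C1[C@H]2COC(=O)[C@@]12C(=O)OCC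
F2 | step 5 | ethyl (4R)-4-[3-methoxy-4-(methoxymethoxy)benzyl]-2-oxotetrahydrofuran-3-carboxylate (C3 epimers) | COCOc1ccc(C[C@H]2COC(=O)C2C(=O)OCC)cc1OC
F3 | step 5 | (4R)-4-[3-methoxy-4-(methoxymethoxy)benzyl]dihydrofuran-2(3H)-one | COCOc1ccc(C[C@H]2COC(=O)C2)cc1OC
F4 | step 5 | (3S,4R)-3-{[3,4-dimethoxy-5-(methoxymethoxy)phenyl](hydroxy)methyl}-4-[3-methoxy-4-(methoxymethoxy)benzyl]dihydrofuran-2(3H)-one (carbinol epimers) | COCOc1ccc(C[C@H]2COC(=O)[C@@H]2C(O)c2cc(OCOC)c(OC)c(OC)c2)cc1OC
F5 | step 5 | methanesulfonate of F4 | COCOc1ccc(C[C@H]2COC(=O)[C@@H]2C(OS(C)(=O)=O)c2cc(OCOC)c(OC)c(OC)c2)cc1OC
F6 | step 1 | diethyl [(1R,5S)-2-imino-3-oxabicyclo[3.1.0]hexan-1-yl]phosphonate | C1[C@H]2COC(=N)[C@@]12P(=O)(OCC)OCC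
F7 | step 6 | (4-bromo-2-methoxyphenoxy)triisopropylsilane | COc1cc(Br)ccc1O[Si](C(C)C)(C(C)C)C(C)C
F8 | step 6 | 3,4-dimethoxy-5-(triisopropylsilyloxy)benzaldehyde | COc1cc(C=O)cc(O[Si](C(C)C)(C(C)C)C(C)C)c1OC
F9 | step 6 | 3-methoxy-4-(triisopropylsilyloxy)phenylmagnesium bromide | COc1cc([Mg]Br)ccc1O[Si](C(C)C)(C(C)C)C(C)C
F10 | step 6 | bromomagnesium enolate of diethyl {(4S)-4-[3-methoxy-4-(triisopropylsilyloxy)benzyl]-2-oxotetrahydrofuran-3-yl}phosphonate | COc1cc(C[C@H]2COC(O[Mg]Br)=C2P(=O)(OCC)OCC)ccc1O[Si](C(C)C)(C(C)C)C(C)C
F11 | step 6 | bis(triisopropylsilyl) ether of 12, (3E,4R) | COc1cc(C[C@H]2COC(=O)/C2=C/c2cc(O[Si](C(C)C)(C(C)C)C(C)C)c(OC)c(OC)c2)ccc1O[Si](C(C)C)(C(C)C)C(C)C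
F12 | step 3 | 3-methoxy-4-(methoxymethoxy)phenyllithium | COCOc1ccc([Li])cc1OC
A1 | alternative 1 | (4R)-3-(3-hydroxy-4,5-dimethoxybenzoyl)-4-[3-methoxy-4-(triisopropylsilyloxy)benzyl]dihydrofuran-2(3H)-one | CC(C)[Si](Oc1ccc(C[C@H]2COC(=O)C2C(=O)c2cc(O)c(OC)c(OC)c2)cc1OC)(C(C)C)C(C)C
A2 | alternative 1 | (4R)-4-[3-methoxy-4-(triisopropylsilyloxy)benzyl]-3-propioloyldihydrofuran-2(3H)-one | CC(C)[Si](Oc1ccc(C[C@H]2COC(=O)C2C(=O)C#C)cc1OC)(C(C)C)C(C)C
A3 | alternative 1 | 3,4-dimethoxyfuran | COc1cocc1OC
A4 | alternative 2 | bis(tert-butyldimethylsilyl) ether of 12, (3E,4R) | COc1cc(C[C@H]2COC(=O)/C2=C/c2cc(O[Si](C)(C)C(C)(C)C)c(OC)c(OC)c2)ccc1O[Si](C)(C)C(C)(C)C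
A5 | alternative 2 | (E)-3-[4-(tert-butyldimethylsilyloxy)-3-methoxyphenyl]allyl (E)-3-[3-(tert-butyldimethylsilyloxy)-4,5-dimethoxyphenyl]acrylate | COc1cc(/C=C/COC(=O)/C=C/c2cc(O[Si](C)(C)C(C)(C)C)c(OC)c(OC)c2)ccc1O[Si](C)(C)C(C)(C)C
A6 | alternative 3 | (3E,4S)-3-[3,4-dimethoxy-5-(methoxymethoxy)benzylidene]-4-(hydroxymethyl)dihydrofuran-2(3H)-one | OC[C@H]1COC(=O)/C1=C/c1cc(OCOC)c(OC)c(OC)c1
A7 | alternative 3 | (E)-3-[3,4-dimethoxy-5-(methoxymethoxy)phenyl]-2-(oxetan-3-yl)acrylic acid | OC(=O)/C(=C/c1cc(OCOC)c(OC)c(OC)c1)C1COC1
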